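**Plan**
- Retrosynthesis: the acetate and the 13E allylic alcohol are cut back to a terminal alkyne (C13–C16 and C14–C15 bonds), the alkyne to (+)-sclareolide (C12–C13 and C13–C14), and sclareolide to a C8-hydroxy C9-ketone (C9–C11).
- Ring A (C1–C5, C10) is cut last, at C1–C10 and C4–C5. With carbonyls at C6 and C9, the C5=C10 edge of ring B is the methyl-bearing double bond of 2,6-dimethyl-1,4-benzoquinone (its two methyls are C17 and C20), and C1–C4 with the gem-dimethyl group is 4-methylpenta-1,3-diene.
- Forward: ring B is bought as the quinone, ring A is closed on it by an enantioselective Diels–Alder reaction, and the side chain is then grown from C9.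
- Stereochemistry: C10 from the chiral catalyst, C5 by epimerisation to the trans-decalin, C8 by α-face epoxidation relayed through a Wharton transposition, C9 by α-face hydrogenation, 13E by syn-carbometalation.
- Helpers: the C6 carbonyl activates and orients the cycloaddition and is removed in the Wharton step; the C9 carbonyl becomes the anchor for the side chain.

Key step: step 1

Numbering: labdane numbering is used in the reasoning for all intermediates (C1–C4 from the diene, C5–C10 from the quinone, C17 on C8, C20 on C10; α is the face opposite C20).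
Assumption: the catalyst made from the (R)-oxazaborolidine of step 1 and HN(SO2CF3)2 is taken to expose the quinone face that leads to the (8aS) adduct; if the adduct proves to be the antipode, the commercially available (S)-oxazaborolidine is used with nothing else changed.

**Step 1**
Reactants: 1 m-xyloquinone (dimethyl-p-benzoquinone with both methyls beside one carbonyl); 2 gem-dimethylbutadiene (methylpentadiene with both methyls on one terminal carbon)
Product: 3 (4aR,8aS)-2,5,5,8a-tetramethyl-4a,5,8,8a-tetrahydronaphthalene-1,4-dione (cis-fused adduct)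
Conditions: (R)-3,3-diphenyl-1-(o-tolyl)tetrahydro-1H,3H-pyrrolo[1,2-c][1,3,2]oxazaborole (20 mol %), HN(SO2CF3)2 (20 mol %), diene in threefold excess, CH2Cl2, −78 → −40 °C
Reagents that add atoms: none
Why: The protonated oxazaborolidine binds the quinone at the C6 carbonyl oxygen (the more basic one, flanked by C–H and not by C–CH3), which makes the methyl-bearing C10 the most electrophilic carbon of the C5=C10 bond; the diene then adds in a concerted but strongly asynchronous normal-demand [4+2] cycloaddition in which its CH2 terminus (C1) bonds to C10 ahead of closure of the Me2C terminus (C4) onto C5. The closest known reaction type is the oxazaborolidinium-catalysed enantioselective Diels–Alder reaction of substituted 1,4-benzoquinones, together with the BF3-promoted additions of 1-substituted dienes to 2,6-dimethylbenzoquinone, which show the same orientation. Ring A closes by intermolecular suprafacial [4+2] cycloaddition onto the preformed ring B, so the angular methyl and the ring-fusion hydrogen come out cis. The quaternary centre C10 is fixed by the catalyst, which blocks one face of the coordinated double bond; C5 is set cis by the suprafacial addition and is corrected in step 2; the diene has no stereogenic terminus, so there is no endo/exo issue. The step needs regioselectivity, secured by the matched polarisation just described and by the steric preference of the Me2C terminus for the CH carbon, and it needs reactivity from a diene whose s-cis form is disfavoured by its Z-methyl, which is helped by the allyl-cation character that the gem-dimethyl group stabilises in the asynchronous transition state and by using the diene in excess.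

**Step 2**
Reactants: 3 cis-fused adduct
Product: 4 (4aS,8aS)-2,5,5,8a-tetramethyl-4a,5,8,8a-tetrahydronaphthalene-1,4-dione (trans-fused enedione)
Conditions: DBU (0.2 equiv), CH2Cl2, rt
Reagents that add atoms: none
Why: C5–H is α to the C6 carbonyl, so base-mediated epimerisation through the dienolate should equilibrate the cis adduct to the trans-fused dione, expected to be favoured as in 5α-H 6-oxo drimanes and labdanes, while the quaternary C10 cannot epimerise.

**Step 3**
Reactants: 4 trans-fused enedione
Product: 5 7α,8α-epoxide of 4 (oxirane oxygen on the face opposite the angular methyl)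
Conditions: 30 % aq. H2O2 (3 equiv), Na2CO3 (0.3 equiv), MeOH, 0 °C
Reagents that add atoms: hydrogen peroxide, OO
Why: Weitz–Scheffer nucleophilic epoxidation of the enedione; the oxirane should close on the α face because a β oxygen on C8 would be 1,3-syn-axial to C20, which sets the C8–O bond α and C17 β.

**Step 4**
Reactants: 5 epoxy dione
Product: 7 (2R,4aS,8aS)-2-hydroxy-2,5,5,8a-tetramethyl-4a,5,8,8a-tetrahydronaphthalen-1(2H)-one, via epoxy hydrazone 6 (not isolated)
Conditions: N2H4·H2O (2.5 equiv), AcOH (0.2 equiv), MeOH, 0 °C → rt
Reagents that add atoms: none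
Why: Wharton transposition: hydrazine should condense at the less hindered C6 carbonyl (C9 lies between two fully substituted carbons), and the epoxy hydrazone collapses with loss of N2 to the C6=C7 alkene and the tertiary C8 alcohol, which keeps the configuration of the epoxide.

**Step 5**
Reactants: 7 hydroxy ketone
Product: 9 butenolide 2,3:6,7:9,11-hexadehydrosclareolide, via acyl ylide 8 (not isolated)
Conditions: Ph3P=C=C=O (1.5 equiv), toluene, 110 °C
Reagents that add atoms: (triphenylphosphoranylidene)ketene, O=C=C=P(c1ccccc1)(c1ccccc1)c1ccccc1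
Why: Bestmann butenolide synthesis: the tertiary alcohol adds to the cumulated ylide and the resulting acyl ylide undergoes an intramolecular Wittig reaction, closing a five-membered ring onto the hindered, non-enolisable C9 ketone that an intermolecular olefination would not reach.

**Step 6**
Reactants: 9 butenolide
Product: 10 (+)-sclareolide, (3aR,5aS,9aS,9bR)-3a,6,6,9a-tetramethyldecahydronaphtho[2,1-b]furan-2(1H)-one
Conditions: H2 (20 bar), 5 % Rh/Al2O3, EtOAc, rt
Reagents that add atoms: none
Why: Heterogeneous hydrogenation saturates C2=C3, C6=C7 and the butenolide C9=C11; hydrogen should reach C9 from the α face because the β face is flanked by the axial methyls C17 and C20, giving the trans-fused lactone, and Rh/Al2O3 is chosen to limit hydrogenolysis of the allylic lactone C8–O bond.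

**Step 7**
Reactants: 10 (+)-sclareolide
Product: 11 sclareolide lactol (8α,12-epoxy-13,14,15,16-tetranorlabdan-12-ol)
Conditions: i-Bu2AlH (1.1 equiv), CH2Cl2, −78 °C
Reagents that add atoms: none
Why: Partial reduction of a γ-lactone to the lactol with one equivalent of i-Bu2AlH at low temperature is standard and stops at the O-aluminated hemiacetal.

**Step 8**
Reactants: 11 lactol
Product: 13 8α,13-epoxy-14,15,16-trinorlabdan-13-ol, via enol ether 12 (not isolated)
Conditions: Ph3P(CH2OMe)Cl (3.5 equiv), KOtBu (3.3 equiv), THF, 0 °C → rt; then 1 M aq. HCl, THF, rt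
Reagents that add atoms: (methoxymethyl)triphenylphosphonium chloride, COC[P+](c1ccccc1)(c1ccccc1)c1ccccc1.[Cl-]; water, O
Why: Wittig methoxymethylenation of the ring-opened hydroxy aldehyde followed by mild acid hydrolysis of the enol ether gives the one-carbon homologue as its six-membered lactol, and because no leaving group is ever placed on C12 the tertiary hydroxyl cannot close a tetrahydrofuran.

**Step 9**
Reactants: 13 homologated lactol
Product: 14 15,16-dinorlabd-13-yn-8α-ol
Conditions: dimethyl (1-diazo-2-oxopropyl)phosphonate (1.5 equiv), K2CO3 (2 equiv), MeOH, rt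
Reagents that add atoms: dimethyl (1-diazo-2-oxopropyl)phosphonate, COP(=O)(OC)C(=[N+]=[N-])C(C)=O
Why: Seyferth–Gilbert homologation in its Ohira–Bestmann form converts the aldehyde in equilibrium with the lactol into the terminal alkyne under mild conditions that leave the tertiary alcohol untouched.

**Step 10**
Reactants: 14 alkyne
Product: 16 (13E)-labd-13-ene-8α,15-diol, via alkenylalane 15 (not isolated)
Conditions: AlMe3 (3 equiv), Cp2ZrCl2 (0.3 equiv), CH2Cl2, 0 °C → rt; volatiles removed; n-BuLi (2.2 equiv), hexane/THF, −78 → 0 °C; (CH2O)n, rt; aqueous work-up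
Reagents that add atoms: trimethylaluminium, C[Al](C)C; paraformaldehyde (as formaldehyde), C=O
Why: Negishi Cp2ZrCl2-catalysed carboalumination adds methyl and aluminium syn across the alkyne with methyl on the internal carbon, and the derived alanate is trapped by formaldehyde with retention, which sets the 13E geometry; the tertiary hydroxyl is carried as its aluminium alkoxide.

**Step 11**
Reactants: 16 diol
Product: 17 (13E)-8α-hydroxylabd-13-en-15-yl acetate (target)
Conditions: Ac2O (1.2 equiv), pyridine, CH2Cl2, 0 °C → rt
Reagents that add atoms: acetic anhydride, CC(=O)OC(C)=O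
Why: Selective acylation of the primary allylic hydroxyl; the hindered tertiary C8 hydroxyl should not react under these conditions.

**Compound list**
1 | 2,6-dimethyl-1,4-benzoquinone | CC1=CC(=O)C=C(C)C1=O | starting material
2 | 4-methylpenta-1,3-diene | C=CC=C(C)C | starting material
3 | (4aR,8aS)-2,5,5,8a-tetramethyl-4a,5,8,8a-tetrahydronaphthalene-1,4-dione (cis-fused) | O=C1[C@@]2(C)CC=CC(C)(C)[C@H]2C(=O)C=C1C | intermediate
4 | (4aS,8aS)-2,5,5,8a-tetramethyl-4a,5,8,8a-tetrahydronaphthalene-1,4-dione (trans-fused) | O=C1[C@@]2(C)CC=CC(C)(C)[C@@H]2C(=O)C=C1C | intermediate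
5 | 7α,8α-epoxide of 4 (oxirane oxygen anti to the angular methyl) | O=C1[C@@]2(C)CC=CC(C)(C)[C@@H]2C(=O)[C@@H]3[C@@]1(C)O3 | intermediate
6 | C6 monohydrazone of epoxy dione 5 | O=C1[C@@]2(C)CC=CC(C)(C)[C@@H]2C(=NN)[C@@H]3[C@@]1(C)O3 | intermediate (not isolated)
7 | (2R,4aS,8aS)-2-hydroxy-2,5,5,8a-tetramethyl-4a,5,8,8a-tetrahydronaphthalen-1(2H)-one | O=C1[C@@]2(C)CC=CC(C)(C)[C@@H]2C=C[C@@]1(C)O | intermediate
8 | (triphenylphosphoranylidene)acetate ester of the C8 hydroxyl of 7 | O=C1[C@@]2(C)CC=CC(C)(C)[C@@H]2C=C[C@@]1(C)OC(=O)C=P(c3ccccc3)(c4ccccc4)c5ccccc5 | intermediate (not isolated)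
9 | 2,3:6,7:9,11-hexadehydrosclareolide (butenolide) | O=C1C=C2[C@@]3(C)CC=CC(C)(C)[C@@H]3C=C[C@@]2(C)O1 | intermediate
10 | (+)-sclareolide | O=C1C[C@@H]2[C@@]3(C)CCCC(C)(C)[C@@H]3CC[C@@]2(C)O1 | intermediate
11 | sclareolide lactol (both C12 epimers) | OC1C[C@@H]2[C@@]3(C)CCCC(C)(C)[C@@H]3CC[C@@]2(C)O1 | intermediate
12 | 13-methoxy-14,15,16-trinorlabd-12-en-8α-ol (E/Z enol ether) | COC=CC[C@@H]1[C@@]2(C)CCCC(C)(C)[C@@H]2CC[C@@]1(C)O | intermediate (not isolated)
13 | 8α,13-epoxy-14,15,16-trinorlabdan-13-ol (both C13 epimers) | OC1CC[C@@H]2[C@@]3(C)CCCC(C)(C)[C@@H]3CC[C@@]2(C)O1 | intermediate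
14 | 15,16-dinorlabd-13-yn-8α-ol | C#CCC[C@@H]1[C@@]2(C)CCCC(C)(C)[C@@H]2CC[C@@]1(C)O | intermediate
15 | dimethyl[(13E)-8α-(dimethylalumanyloxy)-15-norlabd-13-en-14-yl]alane | C[Al](C)/C=C(\C)CC[C@@H]1[C@@]2(C)CCCC(C)(C)[C@@H]2CC[C@@]1(C)O[Al](C)C | intermediate (not isolated)
16 | (13E)-labd-13-ene-8α,15-diol | OC/C=C(\C)CC[C@@H]1[C@@]2(C)CCCC(C)(C)[C@@H]2CC[C@@]1(C)O | intermediate
17 | (13E)-8α-hydroxylabd-13-en-15-yl acetate | CC(=O)OC/C=C(\C)CC[C@@H]1[C@@]2(C)CCCC(C)(C)[C@@H]2CC[C@@]1(C)O | target

Total step count: 11. Longest linear sequence: 11 steps.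

**Steps most likely to fail**

Step 1. The cycloaddition may stall because the s-cis conformer of the diene is hard to reach, the diene may oligomerise under the acid catalyst, or face selection may be poor. The fallback sets out from 1 and comes back at 3. Mesityl oxide is deprotonated at its methyl ketone carbon (LiN(i-Pr)2, THF, −78 °C) and silylated (i-Pr3SiOSO2CF3) to the far more nucleophilic diene 4-methyl-2-(triisopropylsilyloxy)penta-1,3-diene F1. F1 adds to 1 under the same oxazaborolidinium catalysis, a diene class with close precedent for this catalyst, to give the silyl enol ether adduct F2; the silyloxy group reinforces bonding of the CH2 terminus to the methyl-bearing quinone carbon. F2 is converted to the enol triflate F3 (CsF, PhN(SO2CF3)2, MeOCH2CH2OMe, rt). F3 is reduced (Pd(OAc)2, PPh3, HCO2H, n-Bu3N, DMF, 60 °C) to the ring A alkene, which is 3.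

Step 4. Hydrazone formation may be slow or unselective between the two carbonyls, and the vinyl diazene may decompose by paths other than clean loss of N2. The fallback sets out from 5 and comes back at 10. The epoxide is opened reductively at its secondary C7–O bond with sodium phenylselenotriethoxyborate (PhSeSePh, NaBH4, EtOH, AcOH), where selenide attack is possible only at the CH carbon, to give the hydroxy dione F4. F4 is condensed at the less hindered C6 carbonyl to the tosylhydrazone F5 (TsNHNH2, MeOH, rt). F5 is reduced to the methylene compound F6 (catecholborane, CHCl3, 0 °C; then NaOAc·3H2O, reflux). F6 is taken through the conditions of step 5 to the butenolide F7, and F7 is hydrogenated as in step 6 to 10.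

Step 5. Acylation of the hindered tertiary hydroxyl by the ylide may be slow, or the stabilised ylide may fail to attack the neopentyl-type ketone. The fallback sets out from 7 and comes back at 9. Lithium ethoxyacetylide (ethoxyacetylene, n-BuLi, THF, −78 °C, 2.5 equiv), a small linear nucleophile, adds to the C9 ketone to give the ethoxyethynyl diol F8. Dilute acid (aq. H2SO4, THF, 0 °C → rt) then triggers a Meyer–Schuster rearrangement to the unsaturated ester, which lactonises onto the C8 hydroxyl to give 9.

**Further compounds**
F1 | step 1 | 4-methyl-2-(triisopropylsilyloxy)penta-1,3-diene | C=C(O[Si](C(C)C)(C(C)C)C(C)C)C=C(C)C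
F2 | step 1 | cis-fused adduct carrying a C2 triisopropylsilyl enol ether (C2=C3) | O=C1[C@@]2(C)CC(O[Si](C(C)C)(C(C)C)C(C)C)=CC(C)(C)[C@H]2C(=O)C=C1C
F3 | step 1 | cis-fused adduct carrying a C2 enol triflate (C2=C3) | O=C1[C@@]2(C)CC(OS(=O)(=O)C(F)(F)F)=CC(C)(C)[C@H]2C(=O)C=C1C
F4 | step 4 | trans-fused 8α-hydroxy-6,9-dione (C7 methylene, C2=C3 retained) | O=C1[C@@]2(C)CC=CC(C)(C)[C@@H]2C(=O)C[C@@]1(C)O
F5 | step 4 | C6 tosylhydrazone of F4 | O=C1[C@@]2(C)CC=CC(C)(C)[C@@H]2C(=NNS(=O)(=O)c3ccc(C)cc3)C[C@@]1(C)O
F6 | step 4 | trans-fused 8α-hydroxy-9-ketone with C6 and C7 methylene (C2=C3 retained) | O=C1[C@@]2(C)CC=CC(C)(C)[C@@H]2CC[C@@]1(C)O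
F7 | step 4 | 2,3:9,11-tetradehydrosclareolide (butenolide) | O=C1C=C2[C@@]3(C)CC=CC(C)(C)[C@@H]3CC[C@@]2(C)O1
F8 | step 5 | 9-(ethoxyethynyl)-8α,9-diol from 7 (C9 epimers) | CCOC#CC1(O)[C@@]2(C)CC=CC(C)(C)[C@@H]2C=C[C@@]1(C)O
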